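(The rate constants come from no measurement; what happens was integrated by code.)

The catalysed route in this flask runs at 660 /M/s, faster than the 420 /M/s of the uncatalysed route, and the two together make 1080 /M/s. Both rates carry [starting material][dissolved gas], so these cancel from their ratio, and the catalyst comes back from its step. The split is therefore constant. The target share (a selectivity) is the catalysed term divided by the sum of both terms, 61.1%. Equal routes, the zero of this scale at 0.5, need 19.1 µM of catalyst.

    gas phase ⇌ dissolved gas, rate k1*(csat - [dissolved gas]) (k1 = 0.075 /s, csat = 0.013 mM)
    starting material + dissolved gas + catalyst → catalyst + target (k2 = 2.2 × 10⁷ /M²/s)
    starting material + protic impurity → quenched substrate (k3 = 9400 /M/s)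
    starting material + dissolved gas → uncatalysed product (k4 = 420 /M/s)

starting material 2.0 × 10⁻⁴ M; gas phase 0.013 mM (held); protic impurity 0.0400 mM; catalyst 30 µM; time 4.0 min

- target at 4.0 min, in percent of the starting material charged
- the change that raises the amount of target at 4.0 min, in percent of the starting material charged most ("none" if none brings more than 2 percentage points) (amber / grey / violet / none)
- amount of target at 4.0 min, in percent of the starting material charged, after amber

- amber: doubling the saturation concentration of gas phase, all else as stated
- grey: doubling the transfer coefficient of step 1, all else as stated
- violet: doubling the amount of catalyst, all else as stated

By this reckoning, the protic impurity acts first: the half-life of [starting material] by its step, with the impurity held at its charge as if it never ran down, is 1.8 s, shorter than the 49.4 s of the gas routes at saturation. But the impurity is charged at 0.0400 mM against 2.0 × 10⁻⁴ M of starting material, so it can take 20.0% of the charge, and the rest awaits gas. With [dissolved gas] held at saturation, target reaches 47.2%. Held instead at the first balance of transfer and uptake, 30.3% of saturation, target reaches 31.3%. The real [dissolved gas] nears that balance within about 4.04 s and climbs as starting material falls, so this reckoning commits to the midpoint, 39.2%. Amber gives the bracket 42.5% to 48.8%. Violet lifts the share to 75.9%, above what amber and grey leave, so the reckoning picks violet.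

The forecast gives 38% (35% to 41%), 48% after amber (45% to 51%), and violet, since the gas changes give “supplies more gas at the same selectivity”.

The flask gives 37.7%, and 48.1% after amber; violet gains 15 percentage points, against 10 points for amber and 6.1 points for grey. Catalyst at 23.6 µM or 37.8 µM moves target in this flask by 5 points, outside the forecast's range. This flask ends with 37.7% target and 24.0% uncatalysed product, a share read as 61.1% against the reckoned 61.1%. The same flask with 5.0 × 10⁻⁴ M of starting material ends with 53.3% of it unreacted, 23.6% target and 15.0% uncatalysed product, a share read as 61.1%.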